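Readings and results come from a simulation from invented constants; noise was put on by code.

Measure the two substrates as well as the products when you repeat this flask.

| flask | left-handed substrate | right-handed substrate | reagent | free catalyst | racemization catalyst | remark | time |
|---|---|---|---|---|---|---|---|
| west | 0.54 M | 0.54 M | 1.76 M | 2.5 mM | 8 mM | run made earlier |  |
| north | 1.2 M | 1.2 M | 1.76 M | 2.5 mM | 8 mM | run made earlier |  |
| flask | 0.80 M | 0.80 M | 1.76 M | 2.5 mM | 8.0 mM |  | 3.0 h |

| run | time / h | left-handed product / % | right-handed product / % |
|---|---|---|---|
| west | 0.833 | 16 | 8 |
| west | 2.00 | 28 | 12 |
| west | 2.50 | 29 | 13 |
| west | 4.00 | 32 | 14 |
| north | 0.250 | 6 | 0 |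
| north | 0.667 | 15 | 5 |
| north | 1.50 | 19 | 9 |
| north | 4.00 | 28 | 13 |

(readings scatter by 1.5 percentage points)

- free catalyst is single-handed; left-handed substrate and right-handed substrate are mirror images of each other, charged as a racemate, each of them at the stated concentration
- steps under discussion: reagent + free catalyst + left-handed substrate -> free catalyst + left-handed product; reagent + free catalyst + right-handed substrate -> free catalyst + right-handed product; left-handed substrate + racemization catalyst <-> right-handed substrate + racemization catalyst; racemization catalyst -> spent catalyst A; 2 free catalyst -> spent catalyst B
- an excess is below zero if the other one leads

1. left-handed product and right-handed product together, in percent of the left-handed substrate and right-handed substrate charged together, at 3.0 h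
2. excess of left-handed product over right-handed product in the product at 3.0 h
3. whether the exchange between left-handed substrate and right-handed substrate keeps pace with the reaction: how far the product's excess at 3.0 h gets from its value without exchange to its value with instant exchange (above 80% keeps pace, below 20% hardly takes part, else lags behind)

Both hands meet the same reagent on the same free catalyst. If the substrates do not exchange, then however those two fall with time, they cancel from this ratio:

s = ln(left-handed substrate remaining) / ln(right-handed substrate remaining)

Without exchange, each remainder follows from that hand's product over its own charge. The last readings give 3.11 in west and 2.73 in north, with a mean of 2.92. This reading is the selectivity factor: the left-handed substrate's rate per amount present over the right-handed substrate's.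

Now take the left-handed product in the flask at 3.0 h as 28.5%, the mean of west at 2.50 h and north at 4.00 h. Without exchange, that leaves 43.0% of the left-handed substrate, so s leaves 74.9% of the right-handed. My reckoning is then a yield of 41.1% and an excess of 38.8%.

One number is not enough, though. Read with instant exchange, the same last readings give plain product ratios of 2.29 and 2.15, so these product readings leave the choice open. Substrate readings can tell the two apart: without exchange the substrates part, and with instant exchange they stay equal.

The forecast gives 41%, 38%, and an exchange that lags behind: “That points, tentatively, to lagging exchange.”

The flask gives 40.8% and 41.4%, and its exchange hardly takes part, getting 7.7% of the way.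

    reagent + free catalyst + left-handed substrate → free catalyst + left-handed product (k = 2.70 M⁻² min⁻¹)
    reagent + free catalyst + right-handed substrate → free catalyst + right-handed product (k = 0.880 M⁻² min⁻¹)
    left-handed substrate + racemization catalyst ⇌ right-handed substrate + racemization catalyst, rate k3*[racemization catalyst]*[left-handed substrate] forward; the back reaction follows from the equilibrium constant (k = 0.150 M⁻¹ min⁻¹)
    racemization catalyst → spent catalyst A (k = 0.00760 min⁻¹)
    2 free catalyst → spent catalyst B (k = 2.70 M⁻¹ min⁻¹)

In the flask at 3.00 h, 45% of the charged left-handed substrate and 74% of the charged right-handed remain, which puts the ratio of logarithms s at 2.65. Half the left-handed turnover up to 3.00 h is done by 0.658 h, whereas the relaxation half-life of the exchange alone, both ways together, stands at 3.00 h far longer, at 18.9 h.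

In the neighbour flask, charged like this one but with 0.0015 M of free catalyst, 53% of the left-handed substrate remains at 3.0 h, so s puts the right-handed at 80.7% of its charge and the product's excess at 41.4%. Computed for that neighbour flask are 79% of the right-handed substrate and an excess of 43.5%.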